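Ring A (C4a, C5, C6, C7, C8, C8a) is a phloroglucinol. Its oxygens on C5, C7 and C8a, together with the acyl carbon C4 on C4a, spell out a poly-β-carbonyl chain, so the route rests on cutting C4a–C5. The precursor is a (2S)-2-aryl-2,3-dihydropyran-4-one with ring C complete and C2 set. Its C8a carries the chain C8H2–C7(=O)–C6H(prenyl)–C5O2tBu. On heating, C5 is released as an acylketene and the enol-ether carbon C4a attacks it. Ring A closes and aromatises in one base-free operation with prenyl fixed at C6. C2 stems from a BINOL–titanium vinylogous aldol of silylated vanillin, and the chain from a decarboxylative Claisen homologation.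

Key step: step 10

Remarks (flavanone numbering O1, C2–C4, C4a, C5–C8, C8a is used for all intermediates)
- Assumption: (S)-BINOL/Ti(OiPr)4 is taken to direct the nucleophile to the Si face of an aromatic aldehyde, as it does in allylations and in additions of 1,3-bis(silyloxy)dienes. Should the triene respond in the opposite sense, (R)-BINOL is used and nothing else changes.
- Ester at C5: a methyl ester closed with alkoxide was set aside.
  - C6–H is among the most acidic protons of the keto ester, and its enolate switches the ester off.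
  - The forcing basic conditions then needed would enolise C3 and open ring C by retro-oxa-Michael reaction. This would racemise C2, in the pyranone and in the flavanone alike, and would cleave the aryl silyl ether.
  - A tert-butyl ester keeps the skeleton and allows neutral thermal activation.
- Nucleophile: a 1-alkoxy-3-silyloxydiene that still carries a free CH2CO2R group cannot be made regioselectively, because C8–H2 is far more acidic than the terminal methyl group. The ester is therefore carried as its silyl ketene acetal (tris-silyloxy triene).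
- The carbon C6 of the keto ester is stereogenic. It forms as a mixture that the key step erases.

Step 1
Reactants: 1 vanillin
Product: 2 4-(tert-butyldimethylsilyloxy)-3-methoxybenzaldehyde
Conditions: t-BuMe2SiCl, imidazole, CH2Cl2, 0 °C to rt
Reagents that add atoms: tert-butyldimethylsilyl chloride, CC(C)(C)[Si](C)(C)Cl
Why: Imidazole-promoted O-silylation of a phenol masks the acidic 4'-OH with a group that is later removed by fluoride without touching prenyl or C2.

Step 2
Reactants: 3 tert-butyl acetoacetate; 4 N-methoxy-N-methylacetamide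
Product: 5 tert-butyl 3,5-dioxohexanoate
Conditions: LiN(iPr)2 (2.1 equiv), THF, −78 to 0 °C; then 4, −78 to 0 °C; cold 1 M HCl
Reagents that add atoms: none
Why: Claisen-type γ-acylation of a β-keto ester dianion by an N-methoxy-N-methylamide, whose chelated tetrahedral adduct survives until the quench and so prevents over-reaction.

Step 3
Reactants: 5 tert-butyl 3,5-dioxohexanoate
Product: 6 tert-butyl 3-oxo-5-(trimethylsilyloxy)hex-4-enoate
Conditions: Me3SiCl, Et3N, toluene, rt
Reagents that add atoms: trimethylsilyl chloride, C[Si](C)(C)Cl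
Why: Amine-mediated silyl enol ether formation on the strongly enolised 1,3-diketone unit, where either regioisomeric enol ether converges on the same triene in step 4.

Step 4
Reactants: 6 tert-butyl 3-oxo-5-(trimethylsilyloxy)hex-4-enoate
Product: 8 1-tert-butoxy-1,3,5-tris(trimethylsilyloxy)hexa-1,3,5-triene, via bis-silyl dienoate 7 (not isolated)
Conditions: LiN(iPr)2 then Me3SiCl, THF, −78 to 0 °C; repeated once in the same flask; filtered under Ar and used crude
Reagents that add atoms: trimethylsilyl chloride, C[Si](C)(C)Cl
Why: Successive deprotonation and O-silylation (silyl enol ether, then silyl ketene acetal formation) first removes the doubly activated proton at future C8 and then a proton of the terminal methyl group, so that the terminal CH2 (future C3) becomes the most nucleophilic site of a fully masked triketide.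

Step 5
Reactants: 2 4-(tert-butyldimethylsilyloxy)-3-methoxybenzaldehyde; 8 1-tert-butoxy-1,3,5-tris(trimethylsilyloxy)hexa-1,3,5-triene
Product: 10 tert-butyl 2-[(2S)-2-[4-(tert-butyldimethylsilyloxy)-3-methoxyphenyl]-4-oxo-2,3-dihydropyran-6-yl]acetate, via hydroxy diketo ester 9 (not isolated)
Conditions: (S)-BINOL (20 mol %), Ti(OiPr)4 (20 mol %), 4 Å MS, THF, −78 °C to rt; then CH2Cl2, CF3CO2H, 0 °C
Reagents that add atoms: none
Why: Catalytic asymmetric vinylogous Mukaiyama aldol (a formal hetero-Diels–Alder reaction) at the terminal carbon, the known site of attack of such trienes, with the (S)-BINOL–titanium complex shielding the Re face of the aldehyde so that C2 is set as S, followed by acid-induced desilylation and cyclodehydration of the δ-hydroxy-β-diketone to the conjugated dihydropyranone.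

Step 6
Reactants: 10 tert-butyl 2-[(2S)-2-[4-(tert-butyldimethylsilyloxy)-3-methoxyphenyl]-4-oxo-2,3-dihydropyran-6-yl]acetate
Product: 12 2-[(2S)-2-[4-(tert-butyldimethylsilyloxy)-3-methoxyphenyl]-4-oxo-2,3-dihydropyran-6-yl]acetic acid, via trimethylsilyl ester 11 (not isolated)
Conditions: Me3SiOTf, 2,6-lutidine, CH2Cl2, 0 °C; then pH 4 citrate buffer, 0 °C; used without heating
Reagents that add atoms: none
Why: Silyl-triflate-mediated tert-butyl ester cleavage (alkyl–oxygen fission to isobutene) under buffered aprotic conditions avoids hydroxide, which would open the vinylogous ester, and prolonged strong acid, which could ionise the electron-rich benzylic C2–O1 bond.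

Step 7
Reactants: 13 tert-butyl methyl malonate; 14 prenyl bromide
Product: 15 tert-butyl methyl 2-(3-methylbut-2-enyl)malonate (racemic)
Conditions: NaH, THF, 0 °C; then 14, 0 °C to rt (13 in slight excess)
Reagents that add atoms: none
Why: Malonic ester alkylation, an SN2 displacement on a primary allylic bromide, in which a slight excess of malonate suppresses double alkylation.

Step 8
Reactants: 15 tert-butyl methyl 2-(3-methylbut-2-enyl)malonate
Product: 16 2-(tert-butoxycarbonyl)-5-methylhex-4-enoic acid (racemic)
Conditions: KOH (1.05 equiv), MeOH/H2O, 0 °C to rt; then 1 M HCl to pH 3, 0 °C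
Reagents that add atoms: potassium hydroxide, [K+].[OH-]
Why: Chemoselective saponification, since hydroxide attacks the methyl ester while the tert-butyl ester is sterically closed to acyl–oxygen cleavage.

Step 9
Reactants: 12 2-[(2S)-2-[4-(tert-butyldimethylsilyloxy)-3-methoxyphenyl]-4-oxo-2,3-dihydropyran-6-yl]acetic acid; 16 2-(tert-butoxycarbonyl)-5-methylhex-4-enoic acid
Product: 19 tert-butyl 2-(3-methylbut-2-enyl)-3-oxo-4-[(2S)-2-[4-(tert-butyldimethylsilyloxy)-3-methoxyphenyl]-4-oxo-2,3-dihydropyran-6-yl]butanoate (both epimers at C6), via magnesium half-ester salt 17 (not isolated), via acyl imidazolide 18 (not isolated)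
Conditions: 16, Mg(OEt)2, THF, rt, evaporate; separately 12, CDI, THF, 0 °C to rt; combine, THF, rt; cold 0.5 M HCl
Reagents that add atoms: none
Why: Masamune–Brooks decarboxylative Claisen condensation, in which the chelated magnesium enolate of the half ester is C-acylated by the imidazolide under nearly neutral conditions and loses CO2, placing prenyl unambiguously on C6, whose new centre forms as a mixture that step 10 erases.

Step 10
Reactants: 19 tert-butyl 2-(3-methylbut-2-enyl)-3-oxo-4-[(2S)-2-[4-(tert-butyldimethylsilyloxy)-3-methoxyphenyl]-4-oxo-2,3-dihydropyran-6-yl]butanoate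
Product: 21 (2S)-2-[4-(tert-butyldimethylsilyloxy)-3-methoxyphenyl]-5,7-dihydroxy-6-(3-methylbut-2-enyl)chroman-4-one, via acylketene 20 (not isolated)
Conditions: dry toluene (0.005 M), reflux (110 °C), Ar, slow distillative removal of toluene/t-BuOH
Reagents that add atoms: none
Why: Proposed new method: at reflux the tert-butyl β-keto ester loses t-BuOH by the retro-ene path known from transacetoacetylation and gives α-prenyl acylketene 20, whose sp carbon C5 is a far stronger acceptor than an ester lying next to the acidic C6–H. Tautomerisation of the C7 ketone towards C8 makes 20 a dienylketene (C5=C6–C7=C8–C8a=C4a, with the hydrogen of C4a on the inside) that closes ring A by 6π electrocyclisation, in polar terms a 6-exo-dig attack of the enol-ether carbon C4a on C5, and two proton shifts then deliver the 5,7-dihydroxyarene. The closest known reaction types are the dienylketene-to-phenol closure that ends the Danheiser benzannulation and, for the same bond, the base-mediated Claisen cyclisation of 3,5,7-triketo esters to acylphloroglucinols. No stereocentre is made: the mixed centre C6 becomes planar, and C2 is kept because no base is present to enolise C3 and start a retro-oxa-Michael opening of ring C. The step needs C-acylation at C4a rather than O-acylation or aldol folding, and the substrate secures this: the oxygen on C8a is tied up as O1 so that no 2-pyranone can form, the C4 oxygen lies trans to the chain across C4a=C8a, and attack of C6 on the C4 carbonyl would create a strained bicycle with a bridgehead alkene.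

Step 11
Reactants: 21 (2S)-2-[4-(tert-butyldimethylsilyloxy)-3-methoxyphenyl]-5,7-dihydroxy-6-(3-methylbut-2-enyl)chroman-4-one
Product: 22 (2S)-5,7-dihydroxy-2-(4-hydroxy-3-methoxyphenyl)-6-(3-methylbut-2-enyl)chroman-4-one
Conditions: Bu4NF (1.2 equiv), AcOH (2 equiv), THF, 0 °C
Reagents that add atoms: none
Why: Fluoride-induced cleavage of the aryl silyl ether, buffered by acetic acid so that neither a 4'-phenoxide (quinone-methide opening of ring C) nor a C3 enolate can build up and C2 stays S.

Compound list
1 | vanillin (4-hydroxy-3-methoxybenzaldehyde) | COc1cc(C=O)ccc1O | starting material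
2 | 4-(tert-butyldimethylsilyloxy)-3-methoxybenzaldehyde | COc1cc(C=O)ccc1O[Si](C)(C)C(C)(C)C | intermediate
3 | tert-butyl acetoacetate | CC(=O)CC(=O)OC(C)(C)C | starting material
4 | N-methoxy-N-methylacetamide | CC(=O)N(C)OC | starting material
5 | tert-butyl 3,5-dioxohexanoate | CC(=O)CC(=O)CC(=O)OC(C)(C)C | intermediate
6 | tert-butyl 3-oxo-5-(trimethylsilyloxy)hex-4-enoate | CC(O[Si](C)(C)C)=CC(=O)CC(=O)OC(C)(C)C | intermediate
7 | tert-butyl 3,5-bis(trimethylsilyloxy)hexa-2,4-dienoate (not isolated) | CC(O[Si](C)(C)C)=CC(O[Si](C)(C)C)=CC(=O)OC(C)(C)C | intermediate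
8 | 1-tert-butoxy-1,3,5-tris(trimethylsilyloxy)hexa-1,3,5-triene | C=C(O[Si](C)(C)C)C=C(O[Si](C)(C)C)C=C(O[Si](C)(C)C)OC(C)(C)C | intermediate
9 | tert-butyl (7S)-7-[4-(tert-butyldimethylsilyloxy)-3-methoxyphenyl]-7-hydroxy-3,5-dioxoheptanoate (not isolated) | COc1cc([C@@H](O)CC(=O)CC(=O)CC(=O)OC(C)(C)C)ccc1O[Si](C)(C)C(C)(C)C | intermediate
10 | tert-butyl 2-[(2S)-2-[4-(tert-butyldimethylsilyloxy)-3-methoxyphenyl]-4-oxo-2,3-dihydropyran-6-yl]acetate | CC(C)(C)OC(=O)CC1=CC(=O)C[C@@H](c2ccc(O[Si](C)(C)C(C)(C)C)c(OC)c2)O1 | intermediate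
11 | trimethylsilyl 2-[(2S)-2-[4-(tert-butyldimethylsilyloxy)-3-methoxyphenyl]-4-oxo-2,3-dihydropyran-6-yl]acetate (not isolated) | C[Si](C)(C)OC(=O)CC1=CC(=O)C[C@@H](c2ccc(O[Si](C)(C)C(C)(C)C)c(OC)c2)O1 | intermediate
12 | 2-[(2S)-2-[4-(tert-butyldimethylsilyloxy)-3-methoxyphenyl]-4-oxo-2,3-dihydropyran-6-yl]acetic acid | OC(=O)CC1=CC(=O)C[C@@H](c2ccc(O[Si](C)(C)C(C)(C)C)c(OC)c2)O1 | intermediate
13 | tert-butyl methyl malonate | COC(=O)CC(=O)OC(C)(C)C | starting material
14 | prenyl bromide (1-bromo-3-methylbut-2-ene) | CC(C)=CCBr | starting material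
15 | tert-butyl methyl 2-(3-methylbut-2-enyl)malonate (racemic) | COC(=O)C(CC=C(C)C)C(=O)OC(C)(C)C | intermediate
16 | 2-(tert-butoxycarbonyl)-5-methylhex-4-enoic acid (racemic) | OC(=O)C(CC=C(C)C)C(=O)OC(C)(C)C | intermediate
17 | magnesium bis[2-(tert-butoxycarbonyl)-5-methylhex-4-enoate] (not isolated) | [Mg+2].CC(C)=CCC(C(=O)[O-])C(=O)OC(C)(C)C.CC(C)=CCC(C(=O)[O-])C(=O)OC(C)(C)C | intermediate
18 | (2S)-2-[4-(tert-butyldimethylsilyloxy)-3-methoxyphenyl]-6-[2-(imidazol-1-yl)-2-oxoethyl]-2,3-dihydropyran-4-one (not isolated) | O=C(CC1=CC(=O)C[C@@H](c2ccc(O[Si](C)(C)C(C)(C)C)c(OC)c2)O1)n1ccnc1 | intermediate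
19 | tert-butyl 2-(3-methylbut-2-enyl)-3-oxo-4-[(2S)-2-[4-(tert-butyldimethylsilyloxy)-3-methoxyphenyl]-4-oxo-2,3-dihydropyran-6-yl]butanoate (epimers at C6) | CC(C)(C)OC(=O)C(CC=C(C)C)C(=O)CC1=CC(=O)C[C@@H](c2ccc(O[Si](C)(C)C(C)(C)C)c(OC)c2)O1 | intermediate
20 | (2S)-2-[4-(tert-butyldimethylsilyloxy)-3-methoxyphenyl]-6-[6-methyl-2-oxo-3-(oxomethylidene)hept-5-enyl]-2,3-dihydropyran-4-one (acylketene, not isolated) | O=C=C(CC=C(C)C)C(=O)CC1=CC(=O)C[C@@H](c2ccc(O[Si](C)(C)C(C)(C)C)c(OC)c2)O1 | intermediate
21 | (2S)-2-[4-(tert-butyldimethylsilyloxy)-3-methoxyphenyl]-5,7-dihydroxy-6-(3-methylbut-2-enyl)chroman-4-one | COc1cc([C@@H]2CC(=O)c3c(cc(O)c(CC=C(C)C)c3O)O2)ccc1O[Si](C)(C)C(C)(C)C | intermediate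
22 | (2S)-5,7-dihydroxy-2-(4-hydroxy-3-methoxyphenyl)-6-(3-methylbut-2-enyl)chroman-4-one | COc1cc([C@@H]2CC(=O)c3c(cc(O)c(CC=C(C)C)c3O)O2)ccc1O | target

Total step count: 11. Longest linear sequence: 8 (steps 2, 3, 4, 5, 6, 9, 10, 11).

Steps most likely to fail

Step 10 (the labelled step, highest risk).
- What may go wrong: release of the ketene may be slower than hoped. Recapture by t-BuOH, dimerisation, or hydrolysis with decarboxylation may also outrun ring closure by the only weakly nucleophilic C4a.
- Fallback: this uses known chemistry and raises the nucleophile instead of the electrophile. It is the magnesium-alkoxide Claisen cyclisation established for 3,5,7-triketo methyl esters on their way to acylphloroglucinols. It sets out from 12. Dimethyl malonate is alkylated with 14 (NaH, THF) to dimethyl 2-(3-methylbut-2-enyl)malonate F1. This is half-saponified (KOH, MeOH) to 2-(methoxycarbonyl)-5-methylhex-4-enoic acid F2, which Mg(OEt)2 converts into its magnesium salt F3. Acylation of F3 by imidazolide 18, made from 12 as in step 9, gives the methyl keto ester F4. Mg(OMe)2 in THF/MeOH at 0 °C to rt deprotonates C8. The chelated dienolate attacks the ester through C4a, methoxide leaves and the ring aromatises. Mildly acidic work-up brings the route back at 21. Contact with base is kept short, because enolisation at C3 would open ring C and erode C2.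

Step 5.
- What may go wrong: facial selectivity may be poor, the triene may attack through an inner carbon, or turnover may be slow with the electron-rich aldehyde.
- Fallback: the task is divided. C2 is set by the acetate-type Mukaiyama aldol for which BINOL/Ti(OiPr)4 is proven on aromatic aldehydes, and the remaining four carbons come in by dianion acylation. The fallback sets out from 2 and uses 3. Aldehyde 2 reacts with 1-(tert-butylthio)-1-(trimethylsilyloxy)ethene under (S)-BINOL/Ti(OiPr)4 (Et2O, −20 °C, acidic work-up). This should give S-tert-butyl (3S)-3-[4-(tert-butyldimethylsilyloxy)-3-methoxyphenyl]-3-hydroxypropanethioate F5. Et3SiCl and imidazole give its triethylsilyl ether F6. The dianion of 3 (LiN(iPr)2, 2 equiv, THF, −78 °C) is acylated at its terminal carbon by F6 to give tert-butyl (7S)-7-[4-(tert-butyldimethylsilyloxy)-3-methoxyphenyl]-3,5-dioxo-7-(triethylsilyloxy)heptanoate F7. CF3CO2H in CH2Cl2 at 0 °C removes the triethylsilyl group and cyclodehydrates, so the route is rejoined at 10. Steps 2 to 4 then fall away.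

Step 9.
- What may go wrong: enolisation of the imidazolide at C8 with self-condensation, or decarboxylation of the acid before activation, may outrun attack by the hindered magnesium enolate.
- Fallback: a crossed Claisen condensation with a hard ester enolate turns that enolisation to profit. It sets out from 12. 1-Chloro-N,N,2-trimethylprop-1-en-1-amine in CH2Cl2 at 0 °C gives the acid chloride F8 under neutral conditions. tert-Butyl acetate is alkylated (LiN(iPr)2, then 14) to tert-butyl 5-methylhex-4-enoate F9. The lithium enolate of F9 (3 equiv, THF, −78 °C) takes up F8, either directly or through the conjugated ketene formed by loss of HCl. A quench with AcOH at −78 °C brings the route back at 19.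

Further compounds
F1 | step 10 | dimethyl 2-(3-methylbut-2-enyl)malonate | COC(=O)C(CC=C(C)C)C(=O)OC
F2 | step 10 | 2-(methoxycarbonyl)-5-methylhex-4-enoic acid (racemic) | COC(=O)C(CC=C(C)C)C(=O)O
F3 | step 10 | magnesium bis[2-(methoxycarbonyl)-5-methylhex-4-enoate] | [Mg+2].COC(=O)C(CC=C(C)C)C(=O)[O-].COC(=O)C(CC=C(C)C)C(=O)[O-]
F4 | step 10 | methyl 2-(3-methylbut-2-enyl)-3-oxo-4-[(2S)-2-[4-(tert-butyldimethylsilyloxy)-3-methoxyphenyl]-4-oxo-2,3-dihydropyran-6-yl]butanoate (epimers at C6) | COC(=O)C(CC=C(C)C)C(=O)CC1=CC(=O)C[C@@H](c2ccc(O[Si](C)(C)C(C)(C)C)c(OC)c2)O1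
F5 | step 5 | S-tert-butyl (3S)-3-[4-(tert-butyldimethylsilyloxy)-3-methoxyphenyl]-3-hydroxypropanethioate | COc1cc([C@@H](O)CC(=O)SC(C)(C)C)ccc1O[Si](C)(C)C(C)(C)C
F6 | step 5 | S-tert-butyl (3S)-3-[4-(tert-butyldimethylsilyloxy)-3-methoxyphenyl]-3-(triethylsilyloxy)propanethioate | COc1cc([C@@H](O[Si](CC)(CC)CC)CC(=O)SC(C)(C)C)ccc1O[Si](C)(C)C(C)(C)C
F7 | step 5 | tert-butyl (7S)-7-[4-(tert-butyldimethylsilyloxy)-3-methoxyphenyl]-3,5-dioxo-7-(triethylsilyloxy)heptanoate | COc1cc([C@@H](O[Si](CC)(CC)CC)CC(=O)CC(=O)CC(=O)OC(C)(C)C)ccc1O[Si](C)(C)C(C)(C)C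
F8 | step 9 | 2-[(2S)-2-[4-(tert-butyldimethylsilyloxy)-3-methoxyphenyl]-4-oxo-2,3-dihydropyran-6-yl]acetyl chloride | O=C(Cl)CC1=CC(=O)C[C@@H](c2ccc(O[Si](C)(C)C(C)(C)C)c(OC)c2)O1
F9 | step 9 | tert-butyl 5-methylhex-4-enoate | CC(C)=CCCC(=O)OC(C)(C)C
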